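The flask holds 45 mM of E, 58.5 mM of D and 4.5 mM of L, which makes 1.30 D per E, and three earlier runs with other charges show how fast E is lost.

common to all: L 4.5 mM

| run | E | D | remark | time |
|---|---|---|---|---|
| grey | 45 mM | 82 mM | run made earlier |  |
| ochre | 45 mM | 130 mM | run made earlier |  |
| green | 22 mM | 58.5 mM | run made earlier |  |
| flask | 45 mM | 58.5 mM |  | 2.0 min |

| run | time / s | X / % | J / % | E / % |
|---|---|---|---|---|
| grey | 10.0 | 6.7 | 0.9 | 88.3 |
| grey | 25.0 | 20.7 | 0 | 75.8 |
| grey | 50.0 | 39.3 | 0 | 56.4 |
| grey | 80.0 | 55.7 | 2.3 | 43.6 |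
| ochre | 10.0 | 6.9 | 0.5 | 89.3 |
| ochre | 12.0 | 9.4 | 0.6 | 86.0 |
| ochre | 30.0 | 25.5 | 0 | 71.6 |
| ochre | 80.0 | 54.4 | 3.3 | 40.9 |
| green | 20.0 | 19.1 | 0 | 78.0 |
| green | 40.0 | 34.4 | 1.1 | 61.7 |
| green | 50.0 | 43.0 | 0.4 | 56.1 |
| green | 80.0 | 59.4 | 0 | 39.7 |

(scatter of a reading: 1 percentage point)

- amounts and yields of X count J too
- given per volume of solution although it is solid: J
- the numbers in the tables scatter with a standard deviation of 1 percentage point

1. the X and J together standing at 2.0 min, as a percentage of the E charged
2. concentration of X in solution at 2.0 min, in percent of saturation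

1. From the last reading of each run I take ln([E]₀/[E])/t. Grey gives 0.0104 s⁻¹, ochre 0.0112 s⁻¹ and green 0.0115 s⁻¹. I carry one quantity, their mean 0.0110 s⁻¹, the fractional rate: the share of the E present that is lost each second, a pseudo-first-order constant.

2. For the flask I take 0.0110 s⁻¹ as the starting rate, reckoned on the E charged.

3. Raising [D] from grey to ochre multiplies [D] by 1.59 and the fractional rate by a reading of 1.08. I therefore freeze the factor for D at one.

4. The loss of E is the slowing I keep. The rate falls to 0.5 of its value every 62.8 s, so by 2.0 min it stands at a factor of 0.266, about a quarter of its start.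

5. Unslowed, the starting rate would deliver 132 % of the charge. The accumulated slowing leaves 73.4 % for my reckoning of y.

6. The forecast says 71.5 % for y and 106 % for sat. It stands 1.9 points below my figure, and of the rate it says “I shade slightly low for that”.

The flask gives 70.1 % and 101 %.

    E + L ⇌ G (K = 3.40 M⁻¹, k = 164 M⁻¹ s⁻¹)
    G → Z (k = 0.896 s⁻¹)
    D + Z → Q (k = 14.4 M⁻¹ s⁻¹)
    Q → L + X (k = 1.09 s⁻¹)
    J ⇌ X, rate k5*(cs5 - [X]) while solid is left; crystals form when [X] > cs5 (solubility = 24.0 mM, k = 0.595 s⁻¹)

In the flask, E stands at 28.4 % at 2.00 min, against my 26.6 %. The same reckoning on the neighbour with 15 mM of D again gives 73.4 % from the fractional rate. The scheme, however, spends one D for each X, and this charge of D equals 33.3 % of the E, so D is the limiting reagent and that share is the ceiling. The neighbour gives 33.0 %, with D down to 0.99 % of its charge and E still at 57.7 %.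

The earlier runs and the new flask stem from a simulated flask from invented constants.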